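Assumption: germacrone (commercial natural ketone, crystallises from zdravets oil) and angelic acid are taken as inexpensive starting materials; α/β labels use eremophilane numbering with both methyls (C14, C15) β, as in the target SMILES.

**Retrosynthetic overview**
1. Target ⇒ 3α,9β-diol; the two angelates go on last, after the base-sensitive isopropenyl ketone is in place.
2. Diol ⇒ O-silyl isopetasol: C10–H by cis-hydrogenation, C9–O by α′-enolate hydroxylation, C7–H/isopropenyl by kinetic deconjugation.
3. O-Silyl isopetasol ⇒ 3-silyloxy-isogermacrone by one Lewis-acid cascade: transannular C5–C10 closure (eudesmyl cation), then 1,2-H (C5→C4) and 1,2-Me (C10→C5) shifts, i.e. germacrane → eudesmane → eremophilane.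
4. 3-Silyloxy-isogermacrone ⇒ germacrone by conjugation, C3 allylic hydroxylation and Sharpless kinetic resolution; the C3 stereocentre then sets C4 and C5.
5. Ring order: the 10-membered germacrane ring comes with germacrone; both six-membered rings form at once through the transannular bond.

**Route**

Step 1
Reactants: 1 germacrone, (1(10)E,4E)-germacra-1(10),4,7(11)-trien-8-one
Product: 2 isogermacrone, (4E,9E)-germacra-4,7(11),9-trien-8-one
Conditions: t-BuOK (0.2 equiv), t-BuOH/THF, 25 °C
Reagents that add atoms: none
Why: Base-mediated conjugative isomerisation: deprotonation at the doubly activated C9 and γ-reprotonation of the dienolate at C1 move the 1(10)-alkene into conjugation (cross-conjugated dienone, thermodynamic), leaving the (E)-C4=C5 alkene as the only electron-rich olefin; no stereocentre is formed.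

Step 2
Reactants: 2 isogermacrone
Product: 3 rac-(4E,9E)-3-hydroxygermacra-4,7(11),9-trien-8-one
Conditions: SeO2 (0.5 equiv), t-BuOOH (2 equiv), CH2Cl2, 0 → 25 °C
Reagents that add atoms: tert-butyl hydroperoxide CC(C)(C)OO (terminal oxidant; its oxygen is delivered through catalytic selenium dioxide O=[Se]=O)
Why: SeO2/TBHP allylic hydroxylation (ene reaction then [2,3]-shift) attacks only the isolated trisubstituted C4=C5 alkene, at the CH2 on its disubstituted end that is cis to the vinyl H (C3; CH2 > CH3 and E-rule), with the double bond position and geometry retained; the alcohol is racemic.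

Step 3
Reactants: 3 rac-(4E,9E)-3-hydroxygermacra-4,7(11),9-trien-8-one
Product: 4 (3R,4E,9E)-3-hydroxygermacra-4,7(11),9-trien-8-one (recovered slow-reacting enantiomer)
Conditions: Ti(OiPr)4 (0.15 equiv), L-(+)-DIPT (0.2 equiv), t-BuOOH (0.6 equiv), 4 Å MS, CH2Cl2, −20 °C, stopped at about 55–60% conversion
Reagents that add atoms: none
Why: Sharpless kinetic resolution of a secondary allylic alcohol with no substituent cis to the carbinol on the alkene: with L-(+)-tartrate the (3S)-enantiomer is epoxidised fast, so the (3R)-alcohol is recovered in high ee and fixes the absolute configuration of the whole route.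

Step 4
Reactants: 4 (3R,4E,9E)-3-hydroxygermacra-4,7(11),9-trien-8-one
Product: 5 (3R,4E,9E)-3-(tert-butyldimethylsilyloxy)germacra-4,7(11),9-trien-8-one
Conditions: TBSCl, imidazole, DMF, 25 °C
Reagents that add atoms: tert-butyldimethylsilyl chloride CC(C)(C)[Si](C)(C)Cl
Why: Standard silylation; the bulky, non-acylating ether prevents allylic ionisation, oxa-Michael addition to the enone and acyloxy participation in step 5, and biases the C3–O bond pseudoaxial.

Step 5
Reactants: 5 (3R,4E,9E)-3-(tert-butyldimethylsilyloxy)germacra-4,7(11),9-trien-8-one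
Product: 6 3α-(tert-butyldimethylsilyloxy)eremophila-7(11),9-dien-8-one, (3R,4R,5R), O-TBS-isopetasol
Conditions: MeAlCl2 (2.2 equiv), CH2Cl2, −78 → 0 °C; 1 M HCl quench
Reagents that add atoms: none
Why: Proposed new method: MeAlCl2 activates the C9=C10 enone, and the (E)-C4=C5 alkene adds through C5 to C10 in a chair–chair transition state, giving a trans-fused eudesmyl C4 cation/aluminium dienolate zwitterion (C14 axial because it is cis to C8 in the 9E-enone; OTBS pseudoaxial to avoid A(1,2) strain with the C4 methyl, so H3 is equatorial and cannot undergo a semipinacol shift); axial H5 then shifts to C4 (sets 4β-Me, trans to the 3α-oxygen) and the axial C14 methyl shifts from C10 to C5 (sets 5β-Me, cis to C15), regenerating the Lewis-acid-bound 9-en-8-one as the thermodynamic sink; the closest known reaction types are alkylaluminium-halide-initiated enone–alkene cyclisations whose zwitterions undergo sequential 1,2-hydride/1,2-alkyl shifts back to an enone, and acid-induced eudesmane → eremophilane (Westphalen-type) methyl migrations.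

Step 6
Reactants: 6 3α-(tert-butyldimethylsilyloxy)eremophila-7(11),9-dien-8-one
Product: 7 3α-(tert-butyldimethylsilyloxy)-10βH-eremophil-7(11)-en-8-one (cis-decalin)
Conditions: H2 (1 atm), 10% Pd/C, EtOAc, 25 °C
Reagents that add atoms: none
Why: Chemoselective heterogeneous hydrogenation of the trisubstituted C9=C10 enone bond (the tetrasubstituted isopropylidene enone is much slower); hydrogen adds to C10 cis to the angular methyl to give the cis-fused 10βH decalone, as in hydrogenations of 4,4a-dimethyl-octalones and Δ4-3-keto steroids (→ 5β).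

Step 7
Reactants: 7 3α-(tert-butyldimethylsilyloxy)-10βH-eremophil-7(11)-en-8-one
Product: 9 3α-(tert-butyldimethylsilyloxy)-9β-(triethylsilyloxy)-10βH-eremophil-7(11)-en-8-one, via 9β-hydroxy ketone 8 (not isolated)
Conditions: LDA (1.15 equiv), THF, −78 °C; 2-(phenylsulfonyl)-3-phenyloxaziridine (1.3 equiv), −78 °C; then TESCl (2 equiv), −78 → 0 °C
Reagents that add atoms: 2-(phenylsulfonyl)-3-phenyloxaziridine O=S(=O)(c1ccccc1)N1OC1c1ccccc1; triethylsilyl chloride CC[Si](Cl)(CC)CC
Why: Kinetic α′-enolate formation (C9 is the only carbon bearing α-hydrogens) followed by Davis oxaziridine hydroxylation from the convex β-face of the cis-decalin (the α-face is blocked by the axial C4) gives the equatorial 9β-alkoxide, also the thermodynamically preferred ketol epimer, which is silylated in the same flask.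

Step 8
Reactants: 9 3α-(tert-butyldimethylsilyloxy)-9β-(triethylsilyloxy)-10βH-eremophil-7(11)-en-8-one
Product: 11 3α,9β-dihydroxy-7αH,10βH-eremophil-11-en-8-one (7β-isopropenyl), via bis-silyl 11-en-8-one 10 (not isolated)
Conditions: LDA (1.5 equiv), THF/DMPU, −78 → −40 °C; AcOH (3 equiv), −78 °C; then HF·pyridine, THF, 0 → 25 °C
Reagents that add atoms: none
Why: Kinetic deconjugation of an α-alkylidene ketone: γ-deprotonation (C9–H is a hindered α-silyloxy methine) gives the extended dienolate, which is protonated at the α-carbon C7 in the chair-like axial sense from the α-face, placing the isopropenyl group equatorial (7β, also the more stable of the two β,γ-epimers, since 7α would be 1,3-diaxial to C4); fluoride then removes both silyl ethers without base.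

Step 9
Reactants: 11 3α,9β-dihydroxy-7αH,10βH-eremophil-11-en-8-one; 12 angelic acid, (Z)-2-methylbut-2-enoic acid
Product: 13 3α,9β-bis(angeloyloxy)-7αH,10βH-eremophil-11-en-8-one, (3R,4R,5R,7R,9R,10S), the target
Conditions: 12 (5 equiv), 2,4,6-trichlorobenzoyl chloride (5 equiv), Et3N (6 equiv), PhMe, 25 °C; then 11, DMAP (0.5 equiv), 25 → 40 °C
Reagents that add atoms: angelic acid 12 C/C=C(/C)C(=O)O (used as its 2,4,6-trichlorobenzoic mixed anhydride)
Why: Yamaguchi esterification acylates both equatorial secondary alcohols through the mixed anhydride under conditions known to keep the (Z)-angelate geometry, and is mild enough to leave the β,γ-unsaturated ketone and the C7/C9 centres (already in their stable equatorial configurations) untouched; no new stereocentre is formed.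

**Compound list**
1 | germacrone, (1(10)E,4E)-germacra-1(10),4,7(11)-trien-8-one | C/C1=C\CC/C(C)=C/CC(=C(C)C)C(=O)C1 | starting material
2 | isogermacrone, (4E,9E)-germacra-4,7(11),9-trien-8-one | C/C1=C\C(=O)C(=C(C)C)C/C=C(C)/CCC1 | intermediate
3 | rac-(4E,9E)-3-hydroxygermacra-4,7(11),9-trien-8-one | C/C1=C\C(=O)C(=C(C)C)C/C=C(C)/C(O)CC1 | intermediate
4 | (3R,4E,9E)-3-hydroxygermacra-4,7(11),9-trien-8-one | C/C1=C\C(=O)C(=C(C)C)C/C=C(C)/[C@H](O)CC1 | intermediate
5 | (3R,4E,9E)-3-(tert-butyldimethylsilyloxy)germacra-4,7(11),9-trien-8-one | C/C1=C\C(=O)C(=C(C)C)C/C=C(C)/[C@H](O[Si](C)(C)C(C)(C)C)CC1 | intermediate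
6 | 3α-(tert-butyldimethylsilyloxy)eremophila-7(11),9-dien-8-one, (3R,4R,5R), O-TBS-isopetasol | CC(C)=C1C[C@@]2(C)C(CC[C@@H](O[Si](C)(C)C(C)(C)C)[C@@H]2C)=CC1=O | intermediate
7 | 3α-(tert-butyldimethylsilyloxy)-10βH-eremophil-7(11)-en-8-one (cis-decalin) | CC(C)=C1C[C@@]2(C)[C@H](CC[C@@H](O[Si](C)(C)C(C)(C)C)[C@@H]2C)CC1=O | intermediate
8 | 3α-(tert-butyldimethylsilyloxy)-9β-hydroxy-10βH-eremophil-7(11)-en-8-one (not isolated) | CC(C)=C1C[C@@]2(C)[C@H](CC[C@@H](O[Si](C)(C)C(C)(C)C)[C@@H]2C)[C@@H](O)C1=O | intermediate
9 | 3α-(tert-butyldimethylsilyloxy)-9β-(triethylsilyloxy)-10βH-eremophil-7(11)-en-8-one | CC(C)=C1C[C@@]2(C)[C@H](CC[C@@H](O[Si](C)(C)C(C)(C)C)[C@@H]2C)[C@@H](O[Si](CC)(CC)CC)C1=O | intermediate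
10 | 3α-(tert-butyldimethylsilyloxy)-9β-(triethylsilyloxy)-7αH,10βH-eremophil-11-en-8-one (not isolated) | C=C(C)[C@H]1C[C@@]2(C)[C@H](CC[C@@H](O[Si](C)(C)C(C)(C)C)[C@@H]2C)[C@@H](O[Si](CC)(CC)CC)C1=O | intermediate
11 | 3α,9β-dihydroxy-7αH,10βH-eremophil-11-en-8-one | C=C(C)[C@H]1C[C@@]2(C)[C@H](CC[C@@H](O)[C@@H]2C)[C@@H](O)C1=O | intermediate
12 | angelic acid, (Z)-2-methylbut-2-enoic acid | C/C=C(/C)C(=O)O | starting material
13 | 3α,9β-bis(angeloyloxy)-7αH,10βH-eremophil-11-en-8-one, (3R,4R,5R,7R,9R,10S) | C=C(C)[C@H]1C[C@@]2(C)[C@H](CC[C@@H](OC(=O)/C(C)=C\C)[C@@H]2C)[C@@H](OC(=O)/C(C)=C\C)C1=O | target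

**Step count and risks**

Total steps: 9. Longest linear sequence: 9 steps (1 → 13); angelic acid 12 is bought.

The three steps most likely to fail:

Step 5 (cascade). The risks are cyclisation through the conformer with equatorial OTBS (wrong C4/C5 sense, or semipinacol hydride shift to a 3-ketone), ring contraction, or Nazarov closure of the dienone. The fallback sets out from 1 and returns at 6, and triggers the shifts from a rigid epoxide instead. Germacrone 1 is cyclised with a Brønsted acid (TsOH, CH2Cl2) to racemic eudesma-3,7(11)-dien-8-one F1, the 3-ene being separated from its 4(15)- and 4-ene isomers. Shi epoxidation, run as a kinetic resolution with the fructose-derived ketone enantiomer matched to α-face attack on the required antipode, gives 3α,4α-epoxyeudesm-7(11)-en-8-one F2. BF3·OEt2 at −78 °C opens F2 at C4; in the trans-decalin the C3–O bond is locked axial and H3 equatorial, so the axial H5 and then the axial C14 methyl migrate and H9 is lost, giving (+)-isopetasol F3. Silylation (TBSCl, imidazole) returns 6.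

Step 3 (kinetic resolution). At most half of the material is usable, and selectivity on a conformationally mobile 10-membered allylic alcohol is uncertain. The fallback sets out from 3 and returns at 4 by oxidation and catalytic asymmetric reduction. Dess–Martin oxidation of 3 gives the achiral (4E,9E)-germacra-4,7(11),9-triene-3,8-dione F4. CBS reduction with (S)-Me-CBS and catecholborane at −78 °C reduces the C3 enone (large alkenyl versus small CH2 substituent; the hindered cross-conjugated C8 carbonyl is far less reactive) to 4.

Step 8 (deconjugation). The risks are competing C9–H deprotonation, γ-reprotonation back to 9, or protonation from the convex β-face giving the 7-epimer. The fallback sets out from 9 and returns at 10, avoiding the amide base by making the dienolate from a silyl dienol ether. Soft enolisation of 9 (TESOTf, Et3N, CH2Cl2) gives 3α-(tert-butyldimethylsilyloxy)-8,9β-bis(triethylsilyloxy)-10βH-eremophila-7,11-diene F5. Buffered fluoride (TBAF, AcOH, THF, −78 °C) cleaves only the enol silyl ether and protonates the metal-free dienolate at C7 to give 10, which is carried on with HF·pyridine as in step 8. Any 7-epimer is corrected at this stage by brief contact with catalytic DBU, since α-reprotonation is faster than conjugation.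

**Further compounds**
F1 | step 5 | rac-eudesma-3,7(11)-dien-8-one (10β-methyl, 5αH antipode drawn) | CC1=CCC[C@]2(C)CC(=O)C(=C(C)C)C[C@@H]12
F2 | step 5 | 3α,4α-epoxyeudesm-7(11)-en-8-one | C[C@@]12O[C@@H]1CC[C@]3(C)CC(=O)C(=C(C)C)C[C@@H]23
F3 | step 5 | (+)-isopetasol, 3α-hydroxyeremophila-7(11),9-dien-8-one | CC(C)=C1C[C@@]2(C)C(CC[C@@H](O)[C@@H]2C)=CC1=O
F4 | step 3 | (4E,9E)-germacra-4,7(11),9-triene-3,8-dione | C/C1=C\C(=O)C(=C(C)C)C/C=C(C)/C(=O)CC1
F5 | step 8 | 3α-(tert-butyldimethylsilyloxy)-8,9β-bis(triethylsilyloxy)-10βH-eremophila-7,11-diene | C=C(C)C=1C[C@@]2(C)[C@H](CC[C@@H](O[Si](C)(C)C(C)(C)C)[C@@H]2C)[C@@H](O[Si](CC)(CC)CC)C=1O[Si](CC)(CC)CC
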